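Sunday's flask, at 0.0018 M, still held most of its charge as open intermediate at 15.0 h, while Wednesday's, at 0.15 M, was finished by 1.33 h. Amber, at 0.0012 M, lies below Sunday's charge, so it is an extrapolation; green to violet lie between the two earlier runs, violet at 0.10 M being below Wednesday's charge.

all flasks: free catalyst 1 mol%; precatalyst 2.5 mol%
- Sunday's: starting material 0.0018 M; partner 1.8 equiv; run made earlier
- Wednesday's: starting material 0.15 M; partner 1.8 equiv; run made earlier
- amber: starting material 0.0012 M; partner 1.80 equiv; time 30 h
- green: starting material 0.0030 M; partner 1.80 equiv; time 30 h
- grey: starting material 0.010 M; partner 1.80 equiv; time 30 h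
- blue: starting material 0.030 M; partner 1.80 equiv; time 30 h
- violet: starting material 0.10 M; partner 1.80 equiv; time 30 h

- Sunday's (time / h: open intermediate / %, target / %): 3.00: 45.0, 0; 6.00: 59.1, 3.0; 10.0: 62.4, 7.8; 12.0: 61.4, 10.6; 15.0: 59.1, 14.2
- Wednesday's (time / h: open intermediate / %, target / %): 1.33: 0.7, 100.3; 4.00: 0.1, 101.1; 8.00: 0, 99.3; 10.0: 0, 99.3; 15.0: 0.5, 99.5

(each reading ± 0.5 percentage points)

- amount of open intermediate at the end, in percent of the starting material charged for amber, green, grey, blue, violet, in this order
- how that number moves from the first to the last of them (falls all the way / falls, then rises / hardly changes / rises, then falls / rises all the way)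

- a step back or a flat step of under half a point counts as no turn
- "hardly changes" means that all values lie within two and a half points (for a concentration: within two and a half percent of the largest)

My reckoning replaces Sunday's curves by their means. Between 10.0 h and 15.0 h target grows at 0.0211 h⁻¹ per unit of mean open intermediate, a pseudo-first-order constant. Extrapolated back, that line starts at 3.91 h. Open intermediate is 0.689 of what has not yet closed, so that pool drains at 0.0145 h⁻¹.

Partner and catalyst are fixed shares of the charge, so I scale this constant with the square of the charge. Taken first order instead, Wednesday would keep 20.0% undrained at 1.33 h, yet it read 100.3% target. Sunday's lag is longer than that whole interval, so I let the lag shrink inversely with charge.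

For amber this gives 0.156: the drain number, the drain constant times the time after the lag, at that flask's charge. The pool keeps exp(−number) of the charge, and open intermediate is the share above of that pool.

Is one number enough? Sunday's first reading gives an opening constant of 0.353 h⁻¹. Scaled with charge, amber's is 0.235 h⁻¹, far faster than its drain constant of 0.00645 h⁻¹, so in amber the pool forms ahead of its drain. But in my scaling opening goes with the charge and drain with its square, so this ratio goes from 36.4 in amber to 4.38 in grey and 0.438 in violet, where the opening constant is smaller than the drain constant. So one number is not enough across the row: I read it for amber and green. It also holds the drain constant fixed over the run, so my entries from grey upward I trust as small, not as values.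

| Flask | Drain number | Mine | Forecast |
|---|---|---|---|
| amber | 0.156 | 58.9% | 53% |
| green | 1.11 | 22.6% | 25% |
| grey | 13.1 | <0.001% | 0.02% |

Blue I put at hardly any, and violet, with its larger charge, the same. The forecast gives 0% and 0%, and says the row falls all the way. Of its own scaling it says: “I therefore assume k ∝ c², which is the weakest inference here”.

The flasks give 59.6%, 26.8%, 0.0324%, 0% and 0%: the row falls all the way.

    partner + catalyst intermediate → second catalyst + target (k = 0.270 M⁻¹ s⁻¹)
    starting material + free catalyst ⇌ free catalyst + open intermediate (K = 2.50, k = 3.70 M⁻¹ s⁻¹)
    second catalyst + open intermediate ⇌ catalyst intermediate (K = 220 M⁻¹, k = 65.0 M⁻¹ s⁻¹)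
    partner + precatalyst → second catalyst + spent reagent (k = 0.0160 M⁻¹ s⁻¹)

In amber at 30.0 h, the forward opening step has a half-life of 4.3 h, the slowest mode of the whole flask has a far longer one of 67.3 h, and open intermediate is made at 0.320 of the rate at which it is used up. Amber's drain number of 0.156 puts 85.6% of the charge in starting material and open intermediate together against 84.7% in the flask, and green's 1.11 puts 33.0% against 38.5%.

(All runs were generated by integration with constants of no real substance, and the scatter is random.)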